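## The problem

Cladonaphchrom B (14) is a 2-methyl-4-arylchroman: a dihydropyran ring (O1, C2, C3, C4) fused to a benzene ring A (C4a–C8a) that carries a free hydroxyl at C5, with C4 bonded to C1 of a 4,5-dimethoxynaphthalene. The difficulty sits at C4, a diarylmethine wedged between the C5 oxygen of ring A and the peri C8–H of the naphthalene, so a bond from C4 to one of the two aryl groups is the hard bond of the molecule. The two stereocentres, C2 (S, methyl) and C4 (S, aryl), are 1,3-cis on the pyran ring. C4 has no neighbouring functional group through which it could be corrected, so its absolute configuration must come from a catalyst or from the chiral pool. C2 can then be relayed from C4 by addition to an sp2-hybridised C2 on the face away from the C4 aryl group, or the relay can run the other way. The 1,8-dimethoxynaphthalene unit is very electron-rich and will not tolerate strong electrophiles, hard oxidants or ether-cleaving Lewis acids. The C5 phenol needs a mask that comes off without touching the two methyl ethers, and the doubly benzylic C4–H must not be exposed to conditions that move a double bond to C4. The enabling feature is that C4 is a benzylic methine on C4a and the adjacent ring carbon C8a carries O1. If O1 is read as an oxygen inserted into an aryl–carbonyl bond, the ring O1–C2–C3–C4–C4a–C8a contracts to the five-membered ring of a 3-arylindan-1-one with C2 as the carbonyl carbon. That ring can be closed enantioselectively through C4–C4a from a 2'-bromochalcone.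

## Retrosynthesis

**C2–H and O–benzyl (14 ⇒ 12).** The last operation is chosen to create C2 and free the phenol together. Cutting the C2–H bond of 14 leads, through benzyl ether 13, to the exocyclic enol ether 12, in which C2 is sp2 and the C5 oxygen is benzylated. Against the neighbouring option of closing O1–C2 by substitution on a separately made carbinol, this cut needs no second chiral reagent and no separate deprotection. Its price is reliance on the C4 aryl group to steer hydrogen to the opposite face of C2. The forward step must add hydrogen selectively, must not move the double bond toward C4, and must cleave only the benzyl ether.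

**C2=CH2 (12 ⇒ 11).** Removing the methylidene carbon gives the dihydrocoumarin 11. A carbonyl methylenation is preferred to addition of a methyl nucleophile because it cannot add twice and gives the enol ether directly. Lactone 11 has the full ring system and the C4 stereocentre. The forward reaction must be non-basic so that the aryl lactone is not opened.

**O1–C8a (11 ⇒ 10).** Excising O1 contracts the lactone to the 3-arylindan-1-one 10. This cut turns a chroman problem into a carbocycle problem. The other cuts of the pyran ring leave an open-chain diarylmethine whose C4 would have to be set intermolecularly. The forward reaction is a Baeyer–Villiger oxidation in which the aryl carbon must migrate in preference to the methylene group and the oxidant must spare the dimethoxynaphthalene.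

**C4–C4a (10 ⇒ 9), the key cut.** Breaking the bond between the methine carbon and the benzo ring of 10, and placing bromine on the ring carbon, gives the 2'-bromochalcone 9, which is achiral and flat. Of the two aryl bonds to the methine, C4–C4a is preferred over C4–naphthyl because it can be formed intramolecularly, which is the best answer to the crowding. The bromine fixes the site of bond formation between the benzyloxy-bearing carbon and the acyl-bearing carbon. The forward reaction must close a five-membered ring, set the stereocentre from an achiral precursor, and end in reduction instead of β-hydride elimination.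

**Cα=Cβ (9 ⇒ 4 + 7).** The enone double bond is cut into methyl ketone 4 and aldehyde 7. Aldehyde 7 cannot enolise, so the crossed aldol condensation is unambiguous and should give the (E)-alkene that the key step requires. Both fragments are simple substituted arenes.

**The fragments (4 ⇒ 3 ⇒ 2 ⇒ 1; 7 ⇒ 6 ⇒ 5).** Ketone 4 is traced through carbinol 3 and aldehyde 2 to the bromophenol aldehyde 1, which already has bromine between the oxygen and the carbonyl-bearing carbon, so no aromatic substitution is needed on this ring. Aldehyde 7 comes through iminium salt 6 from 1,8-dimethoxynaphthalene 5 by electrophilic formylation para to a methoxy group. The forward reactions are an etherification, a methyl addition, an alcohol oxidation and a formylation.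

## Roads not taken

**Alternative 1:** Cyclobutenone benzannulation. The cut takes ring A itself apart (C4a–C8a, C5–C6 and C8–C8a) and leaves a chain that already holds C2 and C4. In the forward direction cyclobut-2-en-1-one A1 and the siloxyalkyne A2 are heated. A1 opens to a vinylketene, which adds [2+2] to the ynol ether; a second four-electron opening and a six-electron closure then build ring A as the phenol A3. Desilylation of the carbinol, Mitsunobu closure of O1–C2 with inversion, and removal of the aryl silyl ether would finish.

- Merits: the mechanism itself differentiates the two resorcinol oxygens (free hydroxyl for O1, silyl ether for C5). C2 is fixed by an SN2 closure that does not depend on the facial bias of a ring, which is more secure than the hydrogenation of the chosen plan. The naphthalene never meets an oxidant.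
- Weak points: all stereochemistry must be in A2 before the key step. Its C4 is a propargylic, benzylic methine next to an ynol ether, and the usual access to siloxyalkynes is ester homologation to an ynolate under strongly basic conditions, which puts an α-aryl stereocentre at risk. The 1,3-related carbinol needs its own asymmetric step. A1 is volatile and prone to polymerise.
- Comparison: the sequence to A2 alone is likely to be as long as the whole chosen route to indanone 10. The chosen plan creates C4 in the step that forms the crowded bond, from chalcone 9 made by an aldol condensation. Against alternative 1 it must set its dependence on substrate-controlled hydrogenation for C2 and its one peracid step.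

**Alternative 2:** Three-component acyl-arylation of a vinylnaphthalene. The cut removes C2–C3 and C4–C4a at once across the vinyl group of 1-ethenyl-4,5-dimethoxynaphthalene A5; no ring is formed. In the forward direction, near-UV irradiation of (Bu4N)4[W10O32] abstracts the formyl hydrogen of acetaldehyde A4. The acetyl radical adds to the terminal carbon of A5, and the benzylic radical is captured by a nickel catalyst (NiBr2(dme) with a chiral bis(imidazoline)) that carries the aryl group of 1,3-bis(benzyloxy)-2-bromobenzene A6. Reductive elimination gives ketone A7. Reagent-controlled ketone reduction, double debenzylation and Mitsunobu closure onto either of the two equivalent phenols would finish.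

- Merits: the whole carbon skeleton is assembled in one step from three simple pieces. The symmetric resorcinol removes the question of which oxygen becomes O1. The route would be about two steps shorter than the chosen one, and on step economy it is the better plan.
- Weak points: A6 is a 2,6-disubstituted aryl bromide, and the reductive elimination must form the same tri-ortho-encumbered diarylmethine intermolecularly, from a hindered 1-naphthylmethyl radical. That is well outside the steric range in which such radical-relay couplings are reliably enantioselective. Direct acylation of the aryl bromide competes whenever radical capture is slow. The hydridic benzylic and methoxy C–H bonds compete with the aldehyde C–H for the excited tungstate. The electron-rich naphthalene can quench the photocatalyst by electron transfer.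
- Comparison: the chosen plan forms the same crowded bond intramolecularly, in a ring, by two-electron organometallic steps with close analogy, and pays for that security with extra steps.

**Alternative 3:** Benzyloxybenzyne annulation of a chiral-pool aldol alkoxide. The cut removes O1–C8a and C4–C4a; ring A arrives as an aryne and C2 is bought. In the forward direction CsF with a crown ether desilylates both the silylated aldol A8 and the aryne precursor A9. The alkoxide adds to the aryne carbon remote from the benzyloxy group, and the aryl anion formed next to that group attacks the ketone, closing the pyran ring as the tertiary chromanol A10. Dehydration and hydrogenation would then reset C4 relative to C2 and remove the benzyl group.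

- Merits: the absolute configuration at C2 comes from a 3-hydroxybutanoate. The intrinsic regiochemistry of a 3-alkoxyaryne matches the oxygen pattern of ring A. No chiral catalyst and no peracid are needed. In these respects it is better than the chosen plan.
- Weak points: the free alkoxide of a β-hydroxy ketone is set up for retro-aldol cleavage. The aryl anion is generated beside a ketone with acidic α-hydrogens and must add to a hindered, electron-rich naphthyl ketone faster than it is protonated. Alkoxides are modest aryne traps. C4 emerges uncontrolled and needs extra steps. The aryne precursor is itself several steps.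
- Comparison: the 1,3-relay by hydrogenation, here from C2 to C4, is no more secure than the chosen plan's relay from C4 to C2. The chosen plan sets against the advantages of alternative 3 a key step of a reaction class already shown on 2'-halochalcones, with one bond formed under catalyst control.

Key step: step 6

Assumption: the (R)-antipode of the biaryl bisphosphine is taken to favour the (3S)-indanone 10. Both antipodes are available, so if the sense of induction is opposite for this substrate the (S)-ligand is used and nothing else changes. Compounds 1 and 5 are taken as commercial.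

## Route

**Step 1**
Reactants: 1 2-bromo-3-hydroxybenzaldehyde
Product: 2 3-(benzyloxy)-2-bromobenzaldehyde
Conditions: BnBr, K2CO3, DMF, rt
Reagents that add atoms: benzyl bromide, BrCc1ccccc1
Why: Williamson ether synthesis on the phenoxide; the benzyl ether masks the future C5 hydroxyl through the organometallic, basic and peracid steps and is removed in the final hydrogenation.

**Step 2**
Reactants: 2 3-(benzyloxy)-2-bromobenzaldehyde
Product: 3 1-[3-(benzyloxy)-2-bromophenyl]ethan-1-ol (racemic)
Conditions: MeMgBr, THF, −78 → 0 °C; then 1 M HCl, 0 °C
Reagents that add atoms: methylmagnesium bromide, C[Mg]Br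
Why: Grignard addition to the aldehyde; bromine–magnesium exchange is not expected with MeMgBr at low temperature, and the carbinol stereocentre is erased in step 3.

**Step 3**
Reactants: 3 1-[3-(benzyloxy)-2-bromophenyl]ethan-1-ol
Product: 4 1-[3-(benzyloxy)-2-bromophenyl]ethan-1-one
Conditions: Dess–Martin periodinane, CH2Cl2, rt
Reagents that add atoms: none
Why: Dess–Martin oxidation of a secondary benzylic alcohol; the aryl bromide and benzyl ether are inert to it.

**Step 4**
Reactants: 5 1,8-dimethoxynaphthalene
Product: 7 4,5-dimethoxynaphthalene-1-carbaldehyde, via iminium chloride 6 (not isolated)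
Conditions: POCl3, DMF, 0 → 70 °C; then ice–water, rt
Reagents that add atoms: N,N-dimethylformamide, CN(C)C=O; water, O
Why: Vilsmeier–Haack formylation; the chloroiminium electrophile attacks the α-position para to a methoxy group (C4), the first formyl group deactivates the ring against a second, and the iminium salt is hydrolysed on work-up.

**Step 5**
Reactants: 4 1-[3-(benzyloxy)-2-bromophenyl]ethan-1-one; 7 4,5-dimethoxynaphthalene-1-carbaldehyde
Product: 9 (E)-1-[3-(benzyloxy)-2-bromophenyl]-3-(4,5-dimethoxynaphthalen-1-yl)prop-2-en-1-one, via aldol adduct 8 (not isolated)
Conditions: NaOH (aq), EtOH–THF, 0 °C → rt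
Reagents that add atoms: none
Why: Claisen–Schmidt condensation; only ketone 4 can enolise, and E1cB dehydration of the aldol adduct gives the conjugated (E)-enone, the thermodynamic isomer.

**Step 6**
Reactants: 9 (E)-1-[3-(benzyloxy)-2-bromophenyl]-3-(4,5-dimethoxynaphthalen-1-yl)prop-2-en-1-one
Product: 10 (3S)-4-(benzyloxy)-3-(4,5-dimethoxynaphthalen-1-yl)-2,3-dihydro-1H-inden-1-one
Conditions: Pd(OAc)2 (5 mol %), (R)-3,5-Xyl-MeO-BIPHEP (6 mol %), HCO2Na (2 equiv, in portions), DMF–ethylene glycol, 80 °C, degassed
Reagents that add atoms: none
Why: Zerovalent palladium, formed in situ from Pd(OAc)2 and the bisphosphine, inserts into the C–Br bond of 9, and loss of bromide in the protic medium leaves a cationic arylpalladium that binds the enone. Migratory insertion joins the aryl carbon (indanone C3a, the future C4a) to the β-carbon (indanone C3, the future C4) and leaves palladium on the α-carbon as an enolate; this is a 5-endo-trig closure of the five-membered ketone ring, open to a conjugated enone acceptor. The palladium enolate cannot undergo syn β-hydride elimination because the only β-hydrogen is anti to the metal after syn addition, so it is protonated or reduced through a formate-derived hydride, and zerovalent palladium returns with loss of CO2. The closest known reaction type is the palladium-catalysed enantioselective reductive Heck cyclisation of 2'-halochalcones to 3-arylindan-1-ones. The new stereocentre is set in the insertion step by the chiral bisphosphine, which selects one face of the (E)-alkene, so the single alkene geometry from step 5 is essential. Cyclisation must outrun hydride transfer to the arylpalladium and conjugate reduction of the enone; the enone held next to the metal and the portion-wise supply of formate should secure this. The bromine between the benzyloxy and acyl carbons fixes the ring fusion, so the benzyloxy carbon becomes C5 of the chroman.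

**Step 7**
Reactants: 10 (3S)-4-(benzyloxy)-3-(4,5-dimethoxynaphthalen-1-yl)-2,3-dihydro-1H-inden-1-one
Product: 11 (4S)-5-(benzyloxy)-4-(4,5-dimethoxynaphthalen-1-yl)-3,4-dihydro-2H-chromen-2-one
Conditions: mCPBA (1.5 equiv), TsOH·H2O (cat.), CH2Cl2, 0–4 °C, dark
Reagents that add atoms: 3-chloroperoxybenzoic acid, O=C(OO)c1cccc(Cl)c1
Why: Baeyer–Villiger oxidation of an indan-1-one, in which the aryl carbon migrates in preference to the methylene group to give the 3,4-dihydrocoumarin; the stereocentre is remote from the reacting bonds and is untouched, and low temperature with a limited excess of peracid is chosen to spare the naphthalene.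

**Step 8**
Reactants: 11 (4S)-5-(benzyloxy)-4-(4,5-dimethoxynaphthalen-1-yl)-3,4-dihydro-2H-chromen-2-one
Product: 12 (4S)-5-(benzyloxy)-4-(4,5-dimethoxynaphthalen-1-yl)-2-methylidene-3,4-dihydro-2H-chromene
Conditions: Cp2TiMe2 (2.5 equiv), toluene–THF, 65 °C, dark; filtration through basic alumina
Reagents that add atoms: dimethyltitanocene Cp2TiMe2, C[Ti](C)(C1C=CC=C1)C1C=CC=C1
Why: Petasis methylenation; thermally generated Cp2Ti=CH2 adds to the lactone carbonyl and cycloreverts to the enol ether under non-basic conditions that do not open the aryl lactone or touch C4.

**Step 9**
Reactants: 12 (4S)-5-(benzyloxy)-4-(4,5-dimethoxynaphthalen-1-yl)-2-methylidene-3,4-dihydro-2H-chromene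
Product: 14 (2S,4S)-4-(4,5-dimethoxynaphthalen-1-yl)-2-methyl-3,4-dihydro-2H-chromen-5-ol (cladonaphchrom B), via benzyl ether 13 (not isolated)
Conditions: H2 (1 atm), 10% Pd/C, EtOAc, rt; then EtOH added, rt
Reagents that add atoms: none
Why: Heterogeneous catalytic hydrogenation followed by hydrogenolysis of the benzyl ether; the C4 aryl group, pushed pseudo-axial by the neighbouring C5 benzyloxy group, covers one face of the enol ether, so hydrogen should reach C2 from the opposite face and leave the methyl group cis to the aryl group (2S). The endocyclic enol ether isomer, should it form on the catalyst, is expected to give the same result.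

## Compound list

1 | 2-bromo-3-hydroxybenzaldehyde | O=Cc1cccc(O)c1Br | starting material
2 | 3-(benzyloxy)-2-bromobenzaldehyde | O=Cc1cccc(OCc2ccccc2)c1Br | intermediate
3 | 1-[3-(benzyloxy)-2-bromophenyl]ethan-1-ol (racemic) | CC(O)c1cccc(OCc2ccccc2)c1Br | intermediate
4 | 1-[3-(benzyloxy)-2-bromophenyl]ethan-1-one | CC(=O)c1cccc(OCc2ccccc2)c1Br | intermediate
5 | 1,8-dimethoxynaphthalene | COc1cccc2cccc(OC)c12 | starting material
6 | [(4,5-dimethoxynaphthalen-1-yl)methylidene]dimethylammonium chloride | COc1cccc2c(C=[N+](C)C)ccc(OC)c12.[Cl-] | intermediate
7 | 4,5-dimethoxynaphthalene-1-carbaldehyde | COc1cccc2c(C=O)ccc(OC)c12 | intermediate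
8 | 1-[3-(benzyloxy)-2-bromophenyl]-3-(4,5-dimethoxynaphthalen-1-yl)-3-hydroxypropan-1-one (racemic) | COc1cccc2c(C(O)CC(=O)c3cccc(OCc4ccccc4)c3Br)ccc(OC)c12 | intermediate
9 | (E)-1-[3-(benzyloxy)-2-bromophenyl]-3-(4,5-dimethoxynaphthalen-1-yl)prop-2-en-1-one | COc1cccc2c(/C=C/C(=O)c3cccc(OCc4ccccc4)c3Br)ccc(OC)c12 | intermediate
10 | (3S)-4-(benzyloxy)-3-(4,5-dimethoxynaphthalen-1-yl)-2,3-dihydro-1H-inden-1-one | COc1cccc2c([C@@H]3CC(=O)c4cccc(OCc5ccccc5)c43)ccc(OC)c12 | intermediate
11 | (4S)-5-(benzyloxy)-4-(4,5-dimethoxynaphthalen-1-yl)-3,4-dihydro-2H-chromen-2-one | COc1cccc2c([C@@H]3CC(=O)Oc4cccc(OCc5ccccc5)c43)ccc(OC)c12 | intermediate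
12 | (4S)-5-(benzyloxy)-4-(4,5-dimethoxynaphthalen-1-yl)-2-methylidene-3,4-dihydro-2H-chromene | COc1cccc2c([C@@H]3CC(=C)Oc4cccc(OCc5ccccc5)c43)ccc(OC)c12 | intermediate
13 | (2S,4S)-5-(benzyloxy)-4-(4,5-dimethoxynaphthalen-1-yl)-2-methyl-3,4-dihydro-2H-chromene | COc1cccc2c([C@@H]3C[C@H](C)Oc4cccc(OCc5ccccc5)c43)ccc(OC)c12 | intermediate
14 | (2S,4S)-4-(4,5-dimethoxynaphthalen-1-yl)-2-methyl-3,4-dihydro-2H-chromen-5-ol (cladonaphchrom B) | COc1cccc2c([C@@H]3C[C@H](C)Oc4cccc(O)c43)ccc(OC)c12 | target

## Step count and risks

Total step count: 9. Longest linear sequence: 8 steps (1 → 2 → 3 → 4 → 9 → 10 → 11 → 12 → 14); the branch 5 → 7 is one step.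

**Step 6 (key step).** What may go wrong:
- Oxidative addition at a bromide flanked by two ortho substituents is slow.
- Formate may transfer hydride to the arylpalladium before the strained 5-endo insertion, so bromine is lost without ring closure, or the enone may be reduced.
- The arylpalladium may instead palladate the phenyl ring of the neighbouring benzyl ether.
- The bulky β-naphthyl group may lower facial discrimination.
- Basic, hot conditions may erode the configuration of the product through proton shifts by way of its enol.

Fallback: keep the C4–C4a closure but change the metal and the elementary steps. Ketone 4 would be borylated (B2pin2, Pd(dppf)Cl2, KOAc, dioxane, 90 °C) to 1-[3-(benzyloxy)-2-(4,4,5,5-tetramethyl-1,3,2-dioxaborolan-2-yl)phenyl]ethan-1-one F1. F1 would be condensed with aldehyde 7 under mild amine catalysis to (E)-1-[3-(benzyloxy)-2-(4,4,5,5-tetramethyl-1,3,2-dioxaborolan-2-yl)phenyl]-3-(4,5-dimethoxynaphthalen-1-yl)prop-2-en-1-one F2. F2 would be cyclised by rhodium-catalysed asymmetric intramolecular 1,4-addition ([Rh(C2H4)2Cl]2, a chiral phosphoramidite or diene ligand, aq. K3PO4, toluene, 60 °C), returning to the route at 10. No hydride donor is present, and the rhodium enolate is simply protonated by water, so reduction without cyclisation cannot occur.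

**Step 7.** What may go wrong: the aryl ketone reacts slowly, so electrophilic oxidation of the dimethoxynaphthalene ring by the peracid can compete, and migration of the methylene carbon instead of the aryl carbon would give the wrong lactone.

Fallback: insert the oxygen by a hydroperoxide rearrangement instead of a peracid.
- From 10, MeMgBr (THF, −78 °C) would give (3S)-4-(benzyloxy)-3-(4,5-dimethoxynaphthalen-1-yl)-1-methyl-2,3-dihydro-1H-inden-1-ol F3 as a mixture of C1 epimers.
- H2O2 with catalytic H2SO4 (THF, 0 °C) would convert the tertiary benzylic alcohol into (3S)-4-(benzyloxy)-3-(4,5-dimethoxynaphthalen-1-yl)-1-methyl-2,3-dihydro-1H-inden-1-yl hydroperoxide F4.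
- Acid-catalysed Hock rearrangement (BF3·OEt2 cat., CH2Cl2, 0 °C) would shift the aryl carbon from carbon to oxygen. The ring-expanded oxocarbenium ion loses a proton to give (4S)-5-(benzyloxy)-4-(4,5-dimethoxynaphthalen-1-yl)-2-methyl-4H-chromene F5, the endocyclic isomer of 12.
- F5 is hydrogenated under the conditions of step 9 and rejoins the route at 14.

In this rearrangement the aryl group competes only with methyl and methylene, and no peracid is used.

**Step 8.** What may go wrong: methylenation of the hindered aryl lactone may be incomplete, and the acid-labile enol ether may be hydrolysed and ring-opened on work-up or chromatography.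

Fallback: from 11, one equivalent of MeLi (THF, −78 °C, cold quench) would give (4S)-4-[2-(benzyloxy)-6-hydroxyphenyl]-4-(4,5-dimethoxynaphthalen-1-yl)butan-2-one F6, in equilibrium with its cyclic hemiketal. Acid-catalysed cyclodehydration (TsOH cat., toluene, 4 Å sieves, 60 °C) would give the 4H-chromene F5 described above. F5 is hydrogenated under the conditions of step 9 and rejoins the route at 14.

**Step 9.** What may go wrong: facial selectivity at C2 may be poor if the C4 aryl group does not hold the pseudo-axial position, the double bond may migrate on the catalyst toward C4 with loss of its configuration, and debenzylation may be incomplete in the crowded environment.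

Fallback: set C2 by reagent control and SN2 closure instead of by the ring.
- From 12, mild aqueous acid (oxalic acid, THF–H2O, rt) would give ketone F6.
- Reduction with (S)-Me-CBS oxazaborolidine and BH3·SMe2 (THF, −20 °C) is expected by the usual model to give the (R)-carbinol, 3-(benzyloxy)-2-[(1S,3R)-1-(4,5-dimethoxynaphthalen-1-yl)-3-hydroxybutyl]phenol F7.
- Mitsunobu cyclisation (PPh3, DIAD, THF, 0 °C) closes O1–C2 with inversion and returns to the route at 13, which is then debenzylated with H2 and Pd/C to 14.

## Further compounds

F1 | step 6 | 1-[3-(benzyloxy)-2-(4,4,5,5-tetramethyl-1,3,2-dioxaborolan-2-yl)phenyl]ethan-1-one | CC(=O)c1cccc(OCc2ccccc2)c1B1OC(C)(C)C(C)(C)O1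
F2 | step 6 | (E)-1-[3-(benzyloxy)-2-(4,4,5,5-tetramethyl-1,3,2-dioxaborolan-2-yl)phenyl]-3-(4,5-dimethoxynaphthalen-1-yl)prop-2-en-1-one | COc1cccc2c(/C=C/C(=O)c3cccc(OCc4ccccc4)c3B3OC(C)(C)C(C)(C)O3)ccc(OC)c12
F3 | step 7 | (3S)-4-(benzyloxy)-3-(4,5-dimethoxynaphthalen-1-yl)-1-methyl-2,3-dihydro-1H-inden-1-ol (C1 epimers) | COc1cccc2c([C@@H]3CC(C)(O)c4cccc(OCc5ccccc5)c43)ccc(OC)c12
F4 | step 7 | (3S)-4-(benzyloxy)-3-(4,5-dimethoxynaphthalen-1-yl)-1-methyl-2,3-dihydro-1H-inden-1-yl hydroperoxide (C1 epimers) | COc1cccc2c([C@@H]3CC(C)(OO)c4cccc(OCc5ccccc5)c43)ccc(OC)c12
F5 | step 7 | (4S)-5-(benzyloxy)-4-(4,5-dimethoxynaphthalen-1-yl)-2-methyl-4H-chromene | COc1cccc2c([C@@H]3C=C(C)Oc4cccc(OCc5ccccc5)c43)ccc(OC)c12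
F6 | step 8 | (4S)-4-[2-(benzyloxy)-6-hydroxyphenyl]-4-(4,5-dimethoxynaphthalen-1-yl)butan-2-one | COc1cccc2c([C@H](CC(C)=O)c3c(O)cccc3OCc3ccccc3)ccc(OC)c12
F7 | step 9 | 3-(benzyloxy)-2-[(1S,3R)-1-(4,5-dimethoxynaphthalen-1-yl)-3-hydroxybutyl]phenol | COc1cccc2c([C@H](C[C@@H](C)O)c3c(O)cccc3OCc3ccccc3)ccc(OC)c12
A1 | alternative 1 | cyclobut-2-en-1-one | O=C1C=CC1
A2 | alternative 1 | triisopropyl{[(3S,5R)-3-(4,5-dimethoxynaphthalen-1-yl)-5-(triethylsilyloxy)hex-1-yn-1-yl]oxy}silane | COc1cccc2c([C@H](C[C@@H](C)O[Si](CC)(CC)CC)C#CO[Si](C(C)C)(C(C)C)C(C)C)ccc(OC)c12
A3 | alternative 1 | 2-[(1S,3R)-1-(4,5-dimethoxynaphthalen-1-yl)-3-(triethylsilyloxy)butyl]-3-(triisopropylsilyloxy)phenol | COc1cccc2c([C@H](C[C@@H](C)O[Si](CC)(CC)CC)c3c(O)cccc3O[Si](C(C)C)(C(C)C)C(C)C)ccc(OC)c12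
A4 | alternative 2 | acetaldehyde | CC=O
A5 | alternative 2 | 1-ethenyl-4,5-dimethoxynaphthalene | C=Cc1ccc(OC)c2c(OC)cccc12
A6 | alternative 2 | 1,3-bis(benzyloxy)-2-bromobenzene | Brc1c(OCc2ccccc2)cccc1OCc1ccccc1
A7 | alternative 2 | (4S)-4-[2,6-bis(benzyloxy)phenyl]-4-(4,5-dimethoxynaphthalen-1-yl)butan-2-one | COc1cccc2c([C@H](CC(C)=O)c3c(OCc4ccccc4)cccc3OCc3ccccc3)ccc(OC)c12
A8 | alternative 3 | (3S)-1-(4,5-dimethoxynaphthalen-1-yl)-3-(trimethylsilyloxy)butan-1-one | COc1cccc2c(C(=O)C[C@H](C)O[Si](C)(C)C)ccc(OC)c12
A9 | alternative 3 | 3-(benzyloxy)-2-(trimethylsilyl)phenyl trifluoromethanesulfonate | C[Si](C)(C)c1c(OCc2ccccc2)cccc1OS(=O)(=O)C(F)(F)F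
A10 | alternative 3 | (2S)-5-(benzyloxy)-4-(4,5-dimethoxynaphthalen-1-yl)-2-methyl-3,4-dihydro-2H-chromen-4-ol (one C4 epimer drawn) | COc1cccc2c([C@@]3(O)C[C@H](C)Oc4cccc(OCc5ccccc5)c43)ccc(OC)c12
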